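**Retrosynthetic overview**

1. Locants used throughout: C1 (aryl-bearing CH), C2 (acetoxymethyl-bearing CH), C3 (formyl-bearing), C4 (vinylic CH); ring A is the fused benzo ring (6-OMe, 7-OH), ring B the dihydro ring, ring C the pendant 4-hydroxy-3-methoxyphenyl. The target goes back by lipase O-acetylation and chemoselective reduction of the C2-formyl group to the (1S,2R)-2,3-dicarbaldehyde.
2. Ring B is disconnected at C1–C2: intramolecular 1,6-addition of a chiral-amine enamine (C2) to a ring C para-quinone methide (C1), starting from an acyclic (E)-2-arylidenebutanedial.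
3. Enabling feature: C1 is benzylic to rings A and C and para to the free 4-OH of ring C (and para to the 6-OMe of ring A), so a C1–OMe ether ionizes to the quinone methide. C2 carries the future CH2OAc carbon, which at the aldehyde level makes C2 an enamine carbon.
4. The precursor comes from a crossed aldol condensation (C3=C4) of a ring A benzaldehyde with 4,4-dimethoxybutanal; the benzaldehyde comes from the aryllithium of 6-bromovanillin adding to vanillin (C1–C8a).
5. Ring order: rings A and C are bought as two vanillin units; ring B is the only ring made, in the key step.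

Key step: step 8

Remark: C1 is carried racemic in 7–9 and 13–15 because step 8 erases it; 4,4-dimethoxybutanenitrile is taken as the commercial C4 source (TBS = tert-butyldimethylsilyl).

**Route**

Step 1
Reactants: 1 6-bromovanillin (2-bromo-4-hydroxy-5-methoxybenzaldehyde)
Product: 2 2-bromo-4-[(tert-butyldimethylsilyl)oxy]-5-methoxybenzaldehyde
Conditions: TBSCl, imidazole, DMF, rt
Reagents that add atoms: tert-butyldimethylsilyl chloride, CC(C)(C)[Si](C)(C)Cl
Why: Imidazole-mediated O-silylation of the phenol should mask the acidic ring A hydroxyl before the organolithium step.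

Step 2
Reactants: 3 vanillin (4-hydroxy-3-methoxybenzaldehyde)
Product: 4 4-[(tert-butyldimethylsilyl)oxy]-3-methoxybenzaldehyde
Conditions: TBSCl, imidazole, DMF, rt
Reagents that add atoms: tert-butyldimethylsilyl chloride, CC(C)(C)[Si](C)(C)Cl
Why: The same phenol O-silylation should keep the ring C hydroxyl from quenching the aryllithium and from forming a quinone methide before step 8.

Step 3
Reactants: 2 2-bromo-4-[(tert-butyldimethylsilyl)oxy]-5-methoxybenzaldehyde; 4 4-[(tert-butyldimethylsilyl)oxy]-3-methoxybenzaldehyde
Product: 9 racemic 4-[(tert-butyldimethylsilyl)oxy]-2-{[4-[(tert-butyldimethylsilyl)oxy]-3-methoxyphenyl](methoxy)methyl}-5-methoxybenzaldehyde, via lithium hemiaminal alkoxide 5 (not isolated), via aryllithium 6 (not isolated), via dilithium dialkoxide 7 (not isolated), via bis-O-methylated N,O-acetal 8 (not isolated)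
Conditions: MeNHOMe, n-BuLi, THF, −40 °C; add 2; n-BuLi, −78 °C; add 4; MeOTf, −78 → 0 °C; aq. AcOH/NaOAc (pH 4), rt
Reagents that add atoms: methyl trifluoromethanesulfonate, COS(=O)(=O)C(F)(F)F; water, O
Why: In situ protection of the formyl group as a lithium alpha-amino alkoxide should allow bromine–lithium exchange and 1,2-addition of the aryllithium to 4 (C1–C8a bond), after which O-methylation caps the C1 alkoxide (blocking later lactol formation and oxa-Michael addition to the enal) and mild acid hydrolysis of the N,O-acetal returns the aldehyde; C1 is formed racemic.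

Step 4
Reactants: 10 4,4-dimethoxybutanenitrile
Product: 12 4,4-dimethoxybutanal, via N-aluminio imine 11 (not isolated)
Conditions: i-Bu2AlH (1.1 equiv), CH2Cl2, −78 °C; aq. KNaC4H4O6 work-up
Reagents that add atoms: water, O
Why: Partial reduction of a nitrile by a dialkylaluminium hydride should stop at the N-aluminio imine, which hydrolyzes on work-up to the aldehyde while the acetal survives the non-acidic conditions.

Step 5
Reactants: 9 racemic 4-[(tert-butyldimethylsilyl)oxy]-2-{[4-[(tert-butyldimethylsilyl)oxy]-3-methoxyphenyl](methoxy)methyl}-5-methoxybenzaldehyde; 12 4,4-dimethoxybutanal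
Product: 13 racemic (E)-2-{[4-[(tert-butyldimethylsilyl)oxy]-2-{[4-[(tert-butyldimethylsilyl)oxy]-3-methoxyphenyl](methoxy)methyl}-5-methoxyphenyl]methylidene}-4,4-dimethoxybutanal
Conditions: pyrrolidine (30 mol%), 4-(dimethylamino)benzoic acid (30 mol%), slow addition of 12 (2 equiv), CH2Cl2, rt → 40 °C
Reagents that add atoms: none
Why: An amine-catalyzed crossed aldol condensation (enamine of 12 adding to the iminium of the non-enolizable aldehyde 9, then elimination) should form C3=C4 and settle at the E enal, in which the formyl group is trans to ring A and the C2 methylene is cis to it, as the later ring closure needs.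

Step 6
Reactants: 13 racemic (E)-enal dimethyl acetal
Product: 14 racemic (E)-2-{[4-[(tert-butyldimethylsilyl)oxy]-2-{[4-[(tert-butyldimethylsilyl)oxy]-3-methoxyphenyl](methoxy)methyl}-5-methoxyphenyl]methylidene}butanedial
Conditions: pyridinium p-toluenesulfonate (cat.), acetone/H2O (10:1), 40 °C
Reagents that add atoms: water, O
Why: Mild acid-catalyzed acetal hydrolysis should free the aldehyde next to C2 while the aryl silyl ethers stay, and with ring C still silylated the C1 ether cannot collapse to a quinone methide.

Step 7
Reactants: 14 racemic bis-silylated (E)-2-arylidenebutanedial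
Product: 15 racemic (E)-2-{[4-hydroxy-2-[(4-hydroxy-3-methoxyphenyl)(methoxy)methyl]-5-methoxyphenyl]methylidene}butanedial
Conditions: Bu4NF (2.2 equiv), AcOH (2.5 equiv), THF, 0 °C; pH 7 buffer work-up; used at once
Reagents that add atoms: none
Why: Fluoride-driven cleavage of both aryl silyl ethers should proceed under acetic acid buffering, which keeps the medium too weakly basic for aldol reactions of the 1,4-dialdehyde or for loss of methoxide from the now free para-hydroxybenzyl ether.

Step 8
Reactants: 15 racemic (E)-2-{[4-hydroxy-2-[(4-hydroxy-3-methoxyphenyl)(methoxy)methyl]-5-methoxyphenyl]methylidene}butanedial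
Product: 18 (1S,2R)-7-hydroxy-1-(4-hydroxy-3-methoxyphenyl)-6-methoxy-1,2-dihydronaphthalene-2,3-dicarbaldehyde, via para-quinone methide 16 (not isolated), via catalyst-bound enamine 17 (not isolated)
Conditions: (R)-α,α-diphenylprolinol trimethylsilyl ether (20 mol%), diphenyl phosphate (20 mol%), H2O (2 equiv), CHCl3 (0.02 M), 0 °C; crude solution taken directly into step 9
Reagents that add atoms: none
Why: Diphenyl phosphate should ionize the C1 methyl ether, which is para to the free ring C phenol, to para-quinone methide 16 (the racemic C1 centre is erased, so the step is stereoconvergent), while the amine condenses only with the saturated aldehyde to give E-enamine 17; C2 of the enamine then adds to C1 in a 1,6-conjugate addition that re-aromatizes ring C, and water hydrolyzes the iminium to release 18 and the catalyst. The closest known reaction type is the aminocatalytic alpha-alkylation of aldehydes by para-quinone methides or by stabilized benzhydryl cations generated in situ with acid, run here intramolecularly. Ring B closes in a 6-exo-trig mode at the quinone methide carbon (exo also with respect to the enamine double bond), with four of its six atoms already sp2 and C2 held cis to ring A by the E C3=C4 bond. C2 is set by the catalyst: in the E, s-trans enamine the diphenyl(silyloxy)methyl group of the R amine covers one face of C2, so C1 should bond to the open face and give 2R; C1 is set by the cyclic transition state, which should place the quinoid ring C anti to the enamine CH–N arm across the forming bond and so give the trans (1S) isomer, any cis isomer being a separable diastereomer. The step needs chemoselectivity, secured because the alpha-branched, aryl-conjugated C3 enal has no position from which a carbon nucleophile can form, and kinetic control at C2, secured by low temperature, high dilution and immediate reduction of crude 18.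

Step 9
Reactants: 18 (1S,2R)-7-hydroxy-1-(4-hydroxy-3-methoxyphenyl)-6-methoxy-1,2-dihydronaphthalene-2,3-dicarbaldehyde
Product: 19 (1S,2R)-7-hydroxy-2-(hydroxymethyl)-1-(4-hydroxy-3-methoxyphenyl)-6-methoxy-1,2-dihydronaphthalene-3-carbaldehyde
Conditions: NaBH4 (0.3 equiv), EtOH/CH2Cl2 (3:7), −78 °C; aq. NH4Cl
Reagents that add atoms: none
Why: Chemoselective borohydride reduction should take only the saturated C2-formyl group, because the C3-formyl group is conjugated with C3=C4 and the para-oxygenated ring A (a vinylogous ester, or carboxylate once the phenol is deprotonated) and is far less electrophilic; no stereocentre is touched and C2 can no longer epimerize.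

Step 10
Reactants: 19 (1S,2R)-7-hydroxy-2-(hydroxymethyl)-1-(4-hydroxy-3-methoxyphenyl)-6-methoxy-1,2-dihydronaphthalene-3-carbaldehyde
Product: 20 [(1S,2R)-3-formyl-7-hydroxy-1-(4-hydroxy-3-methoxyphenyl)-6-methoxy-1,2-dihydronaphthalen-2-yl]methyl acetate (target)
Conditions: Novozym 435 (immobilized Candida antarctica lipase B), vinyl acetate (5 equiv), THF, 40 °C
Reagents that add atoms: vinyl acetate, C=COC(C)=O
Why: Lipase-catalyzed transesterification should acetylate the primary aliphatic alcohol through the acetyl-enzyme while the two phenols are not accepted as acyl acceptors, and tautomerization of the released vinyl alcohol to acetaldehyde makes the transfer irreversible.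

**Compound list**

1 | 6-bromovanillin (2-bromo-4-hydroxy-5-methoxybenzaldehyde) | COc1cc(C=O)c(Br)cc1O | starting material
2 | 2-bromo-4-[(tert-butyldimethylsilyl)oxy]-5-methoxybenzaldehyde | COc1cc(C=O)c(Br)cc1O[Si](C)(C)C(C)(C)C | intermediate
3 | vanillin (4-hydroxy-3-methoxybenzaldehyde) | COc1cc(C=O)ccc1O | starting material
4 | 4-[(tert-butyldimethylsilyl)oxy]-3-methoxybenzaldehyde | COc1cc(C=O)ccc1O[Si](C)(C)C(C)(C)C | intermediate
5 | lithium hemiaminal alkoxide of 2 with LiN(Me)OMe (racemic) | [Li+].[O-]C(N(C)OC)c1cc(OC)c(O[Si](C)(C)C(C)(C)C)cc1Br | intermediate (not isolated)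
6 | aryllithium from 5 (Li in place of Br) | [Li+].[O-]C(N(C)OC)c1cc(OC)c(O[Si](C)(C)C(C)(C)C)cc1[Li] | intermediate (not isolated)
7 | dilithium dialkoxide from 6 and 4 (stereoisomer mixture) | [Li+].[Li+].[O-]C(N(C)OC)c1cc(OC)c(O[Si](C)(C)C(C)(C)C)cc1C([O-])c1ccc(O[Si](C)(C)C(C)(C)C)c(OC)c1 | intermediate (not isolated)
8 | bis-O-methylated N,O-acetal of 7 (stereoisomer mixture) | CON(C)C(OC)c1cc(OC)c(O[Si](C)(C)C(C)(C)C)cc1C(OC)c1ccc(O[Si](C)(C)C(C)(C)C)c(OC)c1 | intermediate (not isolated)
9 | racemic 4-[(tert-butyldimethylsilyl)oxy]-2-{[4-[(tert-butyldimethylsilyl)oxy]-3-methoxyphenyl](methoxy)methyl}-5-methoxybenzaldehyde | COc1cc(C=O)c(C(OC)c2ccc(O[Si](C)(C)C(C)(C)C)c(OC)c2)cc1O[Si](C)(C)C(C)(C)C | intermediate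
10 | 4,4-dimethoxybutanenitrile | COC(CCC#N)OC | starting material
11 | N-(diisobutylaluminio)imine of 4,4-dimethoxybutanal | COC(CCC=N[Al](CC(C)C)CC(C)C)OC | intermediate (not isolated)
12 | 4,4-dimethoxybutanal | COC(CCC=O)OC | intermediate
13 | racemic (E)-2-{[4-(TBS-oxy)-2-{[4-(TBS-oxy)-3-methoxyphenyl](methoxy)methyl}-5-methoxyphenyl]methylidene}-4,4-dimethoxybutanal | COc1cc(/C=C(\CC(OC)OC)C=O)c(C(OC)c2ccc(O[Si](C)(C)C(C)(C)C)c(OC)c2)cc1O[Si](C)(C)C(C)(C)C | intermediate
14 | racemic (E)-2-{[4-(TBS-oxy)-2-{[4-(TBS-oxy)-3-methoxyphenyl](methoxy)methyl}-5-methoxyphenyl]methylidene}butanedial | COc1cc(/C=C(\CC=O)C=O)c(C(OC)c2ccc(O[Si](C)(C)C(C)(C)C)c(OC)c2)cc1O[Si](C)(C)C(C)(C)C | intermediate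
15 | racemic (E)-2-{[4-hydroxy-2-[(4-hydroxy-3-methoxyphenyl)(methoxy)methyl]-5-methoxyphenyl]methylidene}butanedial | COc1cc(/C=C(\CC=O)C=O)c(C(OC)c2ccc(O)c(OC)c2)cc1O | intermediate
16 | ring C para-quinone methide: (E)-2-{[4-hydroxy-5-methoxy-2-[(3-methoxy-4-oxocyclohexa-2,5-dien-1-ylidene)methyl]phenyl]methylidene}butanedial | COC1=CC(=Cc2cc(O)c(OC)cc2/C=C(\CC=O)C=O)C=CC1=O | intermediate (not isolated)
17 | E-enamine of the saturated aldehyde of 16 with (R)-α,α-diphenylprolinol trimethylsilyl ether | C[Si](C)(C)OC(c1ccccc1)(c1ccccc1)[C@H]1CCCN1/C=C/C(C=O)=C\c1cc(OC)c(O)cc1C=C1C=CC(=O)C(OC)=C1 | intermediate (not isolated)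
18 | (1S,2R)-7-hydroxy-1-(4-hydroxy-3-methoxyphenyl)-6-methoxy-1,2-dihydronaphthalene-2,3-dicarbaldehyde (trans) | COc1cc([C@H]2c3cc(O)c(OC)cc3C=C(C=O)[C@@H]2C=O)ccc1O | intermediate
19 | (1S,2R)-7-hydroxy-2-(hydroxymethyl)-1-(4-hydroxy-3-methoxyphenyl)-6-methoxy-1,2-dihydronaphthalene-3-carbaldehyde (trans) | COc1cc([C@H]2c3cc(O)c(OC)cc3C=C(C=O)[C@@H]2CO)ccc1O | intermediate
20 | [(1S,2R)-3-formyl-7-hydroxy-1-(4-hydroxy-3-methoxyphenyl)-6-methoxy-1,2-dihydronaphthalen-2-yl]methyl acetate (trans) | COc1cc([C@H]2c3cc(O)c(OC)cc3C=C(C=O)[C@@H]2COC(C)=O)ccc1O | target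

**Step count and risks**

Total steps: 10. Longest linear sequence: 8 steps (1, 3, 5, 6, 7, 8, 9, 10).

Steps most likely to fail:

Step 8. The amine may discriminate the enamine faces or the quinone methide faces poorly, the quinone methide may be captured intermolecularly by phenols (oligomerization), or C2 may epimerize before reduction. The fallback gives up asymmetric induction; it sets out from 15 and comes back at 19. Pyrrolidine (20 mol%) and diphenyl phosphate in CHCl3 at rt should close ring B through 16 and its achiral pyrrolidine enamine F1, and reversible enamine formation should equilibrate C2 to the trans dialdehyde as the racemate, that is 18 together with its mirror image, the (1R,2S)-dialdehyde F2. NaBH4 reduction as in step 9 then gives 19 together with the (1R,2S)-hydroxy aldehyde F3, and preparative HPLC on a cellulose tris(3,5-dimethylphenylcarbamate) phase should separate the two.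

Step 5. Self-condensation of the enolizable aldehyde 12 may outrun the crossed condensation with the hindered, electron-rich aryl aldehyde. The fallback replaces the condensation by a Wittig olefination; it sets out from 9 and comes back at 13. 3-Bromo-1,1-dimethoxypropane and PPh3 give (3,3-dimethoxypropyl)triphenylphosphonium bromide F4. KOt-Bu (2 equiv) generates (3,3-dimethoxypropylidene)triphenylphosphorane F5, which is C-formylated with ethyl formate to the stabilized ylide 4,4-dimethoxy-2-(triphenylphosphoranylidene)butanal F6. Heating 9 with F6 in toluene should give 13 with E selectivity.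

Step 3. In the four-stage one-flask sequence the bromine–lithium exchange may be incomplete, the hemiaminal alkoxide may collapse, or the hindered alkoxide may be methylated incompletely. The fallback uses discrete protection and isolated intermediates; it sets out from 2 (with 4) and comes back at 9. HC(OMe)3 with TsOH (cat.) in MeOH converts 2 into the dimethyl acetal 2-bromo-4-[(tert-butyldimethylsilyl)oxy]-1-(dimethoxymethyl)-5-methoxybenzene F7. n-BuLi (THF, −78 °C) gives the aryllithium acetal F8, which adds to 4 to give after work-up the diaryl carbinol acetal F9. Pyridinium p-toluenesulfonate in MeOH (SN1 etherification through the doubly para-oxygenated benzhydryl cation) gives the C1 methyl ether acetal F10, and the same acid in acetone/H2O releases the formyl group to give 9.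

**Further compounds**

F1 | step 8 | E-enamine of the saturated aldehyde of 16 with pyrrolidine | C1CCCN1/C=C/C(C=O)=C\c1cc(OC)c(O)cc1C=C1C=CC(=O)C(OC)=C1
F2 | step 8 | (1R,2S)-7-hydroxy-1-(4-hydroxy-3-methoxyphenyl)-6-methoxy-1,2-dihydronaphthalene-2,3-dicarbaldehyde (enantiomer of 18) | COc1cc([C@@H]2c3cc(O)c(OC)cc3C=C(C=O)[C@H]2C=O)ccc1O
F3 | step 8 | (1R,2S)-7-hydroxy-2-(hydroxymethyl)-1-(4-hydroxy-3-methoxyphenyl)-6-methoxy-1,2-dihydronaphthalene-3-carbaldehyde (enantiomer of 19) | COc1cc([C@@H]2c3cc(O)c(OC)cc3C=C(C=O)[C@H]2CO)ccc1O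
F4 | step 5 | (3,3-dimethoxypropyl)triphenylphosphonium bromide | COC(CC[P+](c1ccccc1)(c1ccccc1)c1ccccc1)OC.[Br-]
F5 | step 5 | (3,3-dimethoxypropylidene)triphenylphosphorane | COC(CC=P(c1ccccc1)(c1ccccc1)c1ccccc1)OC
F6 | step 5 | 4,4-dimethoxy-2-(triphenylphosphoranylidene)butanal | COC(CC(C=O)=P(c1ccccc1)(c1ccccc1)c1ccccc1)OC
F7 | step 3 | 2-bromo-4-[(tert-butyldimethylsilyl)oxy]-1-(dimethoxymethyl)-5-methoxybenzene | COc1cc(C(OC)OC)c(Br)cc1O[Si](C)(C)C(C)(C)C
F8 | step 3 | aryllithium acetal from F7 (Li in place of Br) | COc1cc(C(OC)OC)c([Li])cc1O[Si](C)(C)C(C)(C)C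
F9 | step 3 | racemic diaryl carbinol acetal (C1–OH, formyl group as dimethyl acetal, both phenols as TBS ethers) | COc1cc(C(OC)OC)c(C(O)c2ccc(O[Si](C)(C)C(C)(C)C)c(OC)c2)cc1O[Si](C)(C)C(C)(C)C
F10 | step 3 | racemic C1 methyl ether acetal (dimethyl acetal of 9) | COc1cc(C(OC)OC)c(C(OC)c2ccc(O[Si](C)(C)C(C)(C)C)c(OC)c2)cc1O[Si](C)(C)C(C)(C)C
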